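**Retrosynthetic overview**

1. Target 27 ⇐ 26 ⇐ 25 ⇐ 24: acetonide hydrolysis, acetylation and cis-selective 1,2-reduction of C4=O come last; every skeletal bond is already present in dione 24.
2. Feature used: C8a is the one carbon common to the pyran ring (O1–C2–C3–C4–C4a–C8a) and the carbocycle (C4a–C5–C6–C7–C8–C8a), and in an open chain it is the β-carbon of a C4 ynone. Cutting O1–C8a and C4a–C5 together unfolds both rings into hydroxy ynone ester 21.
3. Ring order in the forward sense: pyran first (O1→C8a, oxa-Michael), carbocycle second (C4a→C5, Dieckmann), both in one flask.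
4. 21 ⇐ C4–C4a bond: acetylide of alkyne ester 15 plus Weinreb amide 18, which carries C2 from ethyl (R)-3-hydroxy-3-phenylpropanoate.
5. 15 ⇐ D-pantolactone: C7 from the chiral pool, C8 by chelate-controlled MeMgBr addition to α-hydroxy ynone 7, then acetonide and CH2OH → CO2Me.

Key step: step 13

Remark: atoms carry the chromene numbering of the target (O1, C2–C4, C4a, C5–C8, C8a) throughout, also in open-chain intermediates. D-pantolactone is the (R)-enantiomer; the target is read as (2R,4R,7R,8R), with 2-Ph/4-OAc cis and the 7,8-diol cis.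

**Route**

Step 1
Reactants: 1 D-pantolactone
Product: 2 (R)-2,4-dihydroxy-N-methoxy-N,3,3-trimethylbutanamide
Conditions: MeNH(OMe)·HCl, i-PrMgCl, THF, −20 → 0 °C; aq NH4Cl; used crude
Reagents that add atoms: N,O-dimethylhydroxylamine hydrochloride, CNOC.Cl
Why: Weinreb aminolysis of the lactone by the chloromagnesium amide opens the ring at the acyl C–O bond without touching C7, and the crude diol is silylated at once so that it cannot relactonise.

Step 2
Reactants: 2 (R)-2,4-dihydroxy-N-methoxy-N,3,3-trimethylbutanamide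
Product: 3 (R)-4-[(tert-butyldimethylsilyl)oxy]-N-methoxy-N,3,3-trimethyl-2-[(trimethylsilyl)oxy]butanamide
Conditions: TBSCl (1.05 equiv), imidazole, DMF, 0 °C; then TMSCl, rt
Reagents that add atoms: tert-butyldimethylsilyl chloride, CC(C)(C)[Si](C)(C)Cl; chlorotrimethylsilane, C[Si](C)(C)Cl
Why: Silylation under Corey conditions takes the primary OH first (TBS), and TMSCl then caps the hindered secondary OH so that no free alkoxide sits next to the amide or the silyl ether in step 3.

Step 3
Reactants: 3 (R)-4-[(tert-butyldimethylsilyl)oxy]-N-methoxy-N,3,3-trimethyl-2-[(trimethylsilyl)oxy]butanamide; 4 ethynyltrimethylsilane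
Product: 7 (R)-6-[(tert-butyldimethylsilyl)oxy]-4-hydroxy-5,5-dimethyl-1-(trimethylsilyl)hex-1-yn-3-one, via lithium (trimethylsilyl)acetylide 5 (not isolated), via O-trimethylsilyl ynone 6 (not isolated)
Conditions: 4 (2 equiv), n-BuLi, THF, −78 °C; then 3, −78 → 0 °C; 1 M HCl, THF, 0 °C, 15 min
Reagents that add atoms: none
Why: Weinreb ketone synthesis: the chelated tetrahedral adduct stops at the ketone stage, and the cold acidic quench keeps the liberated amine from adding to the ynone and hydrolyses the labile secondary O–TMS ether while O–TBS and C–TMS stay.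

Step 4
Reactants: 7 (R)-6-[(tert-butyldimethylsilyl)oxy]-4-hydroxy-5,5-dimethyl-1-(trimethylsilyl)hex-1-yn-3-one; 8 methylmagnesium bromide
Product: 10 (3S,4R)-6-[(tert-butyldimethylsilyl)oxy]-3,5,5-trimethyl-1-(trimethylsilyl)hex-1-yne-3,4-diol, via bromomagnesium alkoxide chelate 9 (not isolated)
Conditions: MeMgBr (3 equiv), THF, −78 °C; aq NH4Cl
Reagents that add atoms: none
Why: Cram chelate-controlled Grignard 1,2-addition: the first equivalent forms the magnesium alkoxide, which ties the C8 ketone into a five-membered chelate, and methyl then adds from the face opposite the quaternary C6 group, so C8 is set (3S here) with the alkynyl group cis to the C6 chain, as the 7,8-cis diol requires; the steric Felkin–Anh model with the tert-alkyl group anti points to the same face.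

Step 5
Reactants: 10 (3S,4R)-6-[(tert-butyldimethylsilyl)oxy]-3,5,5-trimethyl-1-(trimethylsilyl)hex-1-yne-3,4-diol
Product: 11 tert-butyldimethyl{2-methyl-2-[(4R,5S)-2,2,5-trimethyl-5-[(trimethylsilyl)ethynyl]-1,3-dioxolan-4-yl]propoxy}silane
Conditions: 2-methoxypropene, PPTS (cat.), CH2Cl2, 0 °C → rt
Reagents that add atoms: 2-methoxypropene, C=C(C)OC
Why: Acid-catalysed acetonide formation on the only free 1,2-diol, which fixes the alkynyl group and the C6 chain cis on a dioxolane; PPTS spares the TBS ether.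

Step 6
Reactants: 11 tert-butyldimethyl{2-methyl-2-[(4R,5S)-2,2,5-trimethyl-5-[(trimethylsilyl)ethynyl]-1,3-dioxolan-4-yl]propoxy}silane
Product: 12 2-[(4R,5S)-5-ethynyl-2,2,5-trimethyl-1,3-dioxolan-4-yl]-2-methylpropan-1-ol
Conditions: TBAF (2.5 equiv), THF, 0 °C → rt; aq NH4Cl
Reagents that add atoms: none
Why: Fluoride desilylation cleaves the O–TBS ether and the alkynyl C–Si bond in one operation and leaves the acetonide alone.

Step 7
Reactants: 12 2-[(4R,5S)-5-ethynyl-2,2,5-trimethyl-1,3-dioxolan-4-yl]-2-methylpropan-1-ol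
Product: 14 2-[(4R,5S)-5-ethynyl-2,2,5-trimethyl-1,3-dioxolan-4-yl]-2-methylpropanoic acid, via aldehyde 13 (not isolated)
Conditions: TEMPO (cat.), NaOCl (cat.), NaClO2, MeCN/phosphate buffer (pH 6.7), 35 °C
Reagents that add atoms: sodium chlorite, [Na+].[O-]Cl=O
Why: Zhao oxidation (TEMPO/bleach to the aldehyde, chlorite to the acid) at near-neutral pH tolerates acetonide and terminal alkyne, and the α-quaternary aldehyde cannot epimerise.

Step 8
Reactants: 14 2-[(4R,5S)-5-ethynyl-2,2,5-trimethyl-1,3-dioxolan-4-yl]-2-methylpropanoic acid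
Product: 15 methyl 2-[(4R,5S)-5-ethynyl-2,2,5-trimethyl-1,3-dioxolan-4-yl]-2-methylpropanoate
Conditions: MeI, K2CO3, DMF, rt
Reagents that add atoms: iodomethane, CI
Why: SN2 O-alkylation of the carboxylate is insensitive to the hindrance at the neopentyl acyl carbon, and K2CO3 does not deprotonate the alkyne.

Step 9
Reactants: 16 ethyl (R)-3-hydroxy-3-phenylpropanoate
Product: 17 (R)-3-hydroxy-N-methoxy-N-methyl-3-phenylpropanamide
Conditions: MeNH(OMe)·HCl, i-PrMgCl, THF, −20 °C; aq NH4Cl
Reagents that add atoms: N,O-dimethylhydroxylamine hydrochloride, CNOC.Cl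
Why: Direct ester-to-Weinreb-amide aminolysis with the chloromagnesium amide tolerates the free hydroxyl as its magnesium alkoxide and does not touch the carbinol centre.

Step 10
Reactants: 17 (R)-3-hydroxy-N-methoxy-N-methyl-3-phenylpropanamide
Product: 18 (R)-N-methoxy-N-methyl-3-phenyl-3-[(triethylsilyl)oxy]propanamide
Conditions: TESCl, imidazole, CH2Cl2, 0 °C
Reagents that add atoms: chlorotriethylsilane, CC[Si](Cl)(CC)CC
Why: Standard silylation; the TES ether survives the acetylide coupling and comes off later under buffered, non-basic conditions.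

Step 11
Reactants: 15 methyl 2-[(4R,5S)-5-ethynyl-2,2,5-trimethyl-1,3-dioxolan-4-yl]-2-methylpropanoate; 18 (R)-N-methoxy-N-methyl-3-phenyl-3-[(triethylsilyl)oxy]propanamide
Product: 20 methyl 2-methyl-2-{(4R,5S)-2,2,5-trimethyl-5-[(5R)-3-oxo-5-phenyl-5-[(triethylsilyl)oxy]pent-1-yn-1-yl]-1,3-dioxolan-4-yl}propanoate, via lithium acetylide 19 (not isolated)
Conditions: 15, LDA (1.0 equiv), THF, −78 °C; then 18 (1.3 equiv), −78 → 0 °C; AcOH, −78 °C
Reagents that add atoms: none
Why: Acylation of a lithium acetylide by a Weinreb amide forms C4–C4a; the methyl ester has no α-hydrogen and a neopentyl carbonyl, so LDA only deprotonates the alkyne and the acetylide chooses the amide.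

Step 12
Reactants: 20 methyl 2-methyl-2-{(4R,5S)-2,2,5-trimethyl-5-[(5R)-3-oxo-5-phenyl-5-[(triethylsilyl)oxy]pent-1-yn-1-yl]-1,3-dioxolan-4-yl}propanoate
Product: 21 methyl 2-{(4R,5S)-5-[(5R)-5-hydroxy-3-oxo-5-phenylpent-1-yn-1-yl]-2,2,5-trimethyl-1,3-dioxolan-4-yl}-2-methylpropanoate
Conditions: HF·pyridine, pyridine, THF, 0 °C
Reagents that add atoms: none
Why: Buffered HF·pyridine cleaves the TES ether without base, so the β-hydroxy ynone is freed without retro-aldol or premature cyclisation, and acetonide and ester stay intact.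

Step 13
Reactants: 21 methyl 2-{(4R,5S)-5-[(5R)-5-hydroxy-3-oxo-5-phenylpent-1-yn-1-yl]-2,2,5-trimethyl-1,3-dioxolan-4-yl}-2-methylpropanoate
Product: 24 (2R,7R,8R)-7,8-(isopropylidenedioxy)-6,6,8-trimethyl-2-phenyl-2,3,7,8-tetrahydro-4H-chromene-4,5(6H)-dione, via sodium alkoxide 22 (not isolated), via C4a anion 23 (not isolated)
Conditions: NaHMDS (1.0 equiv), THF (0.01 M), −78 → −30 °C; AcOH, −78 °C
Reagents that add atoms: none
Why: Proposed new method: NaHMDS turns the C2–OH into alkoxide 22, whose oxygen adds anti and 6-endo-dig to the ynone carbon C8a and leaves in 23 an sp2 carbanion (a bent cyclic allenolate) at C4a with its lobe in the ring plane, cis to C8, from where it attacks the C5 ester 6-exo-trig and expels methoxide to give 24. The closest known reactions are the 6-endo oxa-Michael cyclisation of δ-hydroxy ynones to 2,3-dihydro-4H-pyran-4-ones and Michael-initiated Dieckmann closures (thiosalicylate plus ynoate to thiochromone); new is their union in one chain with a ring-bound, non-delocalised C4a anion. The pyran closes 6-endo-dig (O1–C8a) and the carbocycle 6-exo-trig (C4a–C5), the latter helped because the dioxolane holds the ester-bearing C6 and C8a cis. No stereocentre is formed; C2, C7 and C8 are carried through, C2 with retention as long as the aldolate does not revert. The step needs C-acylation to outrun proton capture at C4a and retro-aldol loss of benzaldehyde, and O1–C8a rather than O1–C5 regiochemistry: the first is served by a dilute aprotic medium whose only acid is the weak, hindered HN(SiMe3)2 and by the ester sitting next to the anion, the second is fixed because the ring oxygen is in place before ring A exists. AcOH is added at −78 °C before the liberated methoxide can enolise C3 and open the pyranone by β-elimination.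

Step 14
Reactants: 24 (2R,7R,8R)-7,8-(isopropylidenedioxy)-6,6,8-trimethyl-2-phenyl-2,3,7,8-tetrahydro-4H-chromene-4,5(6H)-dione
Product: 25 (2R,4R,7R,8R)-4-hydroxy-7,8-(isopropylidenedioxy)-6,6,8-trimethyl-2-phenyl-2,3,4,6,7,8-hexahydro-5H-chromen-5-one
Conditions: NaBH4, CeCl3·7H2O, MeOH, −78 °C
Reagents that add atoms: none
Why: Luche reduction: hydride adds 1,2 to the C4 ketone, which has a CH2 neighbour whereas C5 is shielded by the C6 gem-dimethyl group, and axial delivery on the half-chair with pseudo-equatorial phenyl should give the pseudo-equatorial 4-OH cis to C2-Ph (4R), as in reductions of 2-substituted dihydropyranones and flavanones.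

Step 15
Reactants: 25 (2R,4R,7R,8R)-4-hydroxy-7,8-(isopropylidenedioxy)-6,6,8-trimethyl-2-phenyl-2,3,4,6,7,8-hexahydro-5H-chromen-5-one
Product: 26 (2R,4R,7R,8R)-7,8-(isopropylidenedioxy)-6,6,8-trimethyl-5-oxo-2-phenyl-3,4,5,6,7,8-hexahydro-2H-chromen-4-yl acetate
Conditions: Ac2O, pyridine, DMAP (cat.), CH2Cl2, 0 °C
Reagents that add atoms: acetic anhydride, CC(=O)OC(C)=O
Why: DMAP-catalysed acylation of the only free hydroxyl; the C–O bond at C4 is not broken, so the configuration is kept.

Step 16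
Reactants: 26 (2R,4R,7R,8R)-7,8-(isopropylidenedioxy)-6,6,8-trimethyl-5-oxo-2-phenyl-3,4,5,6,7,8-hexahydro-2H-chromen-4-yl acetate
Product: 27 (2R,4R,7R,8R)-7,8-dihydroxy-6,6,8-trimethyl-5-oxo-2-phenyl-3,4,5,6,7,8-hexahydro-2H-chromen-4-yl acetate (CNP0123729.1)
Conditions: AcOH/H2O (4:1), 45 °C
Reagents that add atoms: none
Why: Mild acid-catalysed acetal hydrolysis frees the cis-7,8-diol; the enol ether is deactivated by the C5 carbonyl, and the acetate should survive aqueous acetic acid.

**Compound list**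

1 | D-pantolactone, (R)-3-hydroxy-4,4-dimethyldihydrofuran-2(3H)-one | CC1(C)COC(=O)[C@@H]1O | starting material
2 | (R)-2,4-dihydroxy-N-methoxy-N,3,3-trimethylbutanamide | CON(C)C(=O)[C@H](O)C(C)(C)CO | intermediate
3 | (R)-4-[(tert-butyldimethylsilyl)oxy]-N-methoxy-N,3,3-trimethyl-2-[(trimethylsilyl)oxy]butanamide | CON(C)C(=O)[C@H](O[Si](C)(C)C)C(C)(C)CO[Si](C)(C)C(C)(C)C | intermediate
4 | ethynyltrimethylsilane | C#C[Si](C)(C)C | starting material
5 | lithium (trimethylsilyl)acetylide | [Li]C#C[Si](C)(C)C | intermediate (not isolated)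
6 | (R)-6-[(tert-butyldimethylsilyl)oxy]-5,5-dimethyl-1-(trimethylsilyl)-4-[(trimethylsilyl)oxy]hex-1-yn-3-one | C[Si](C)(C)C#CC(=O)[C@H](O[Si](C)(C)C)C(C)(C)CO[Si](C)(C)C(C)(C)C | intermediate (not isolated)
7 | (R)-6-[(tert-butyldimethylsilyl)oxy]-4-hydroxy-5,5-dimethyl-1-(trimethylsilyl)hex-1-yn-3-one | C[Si](C)(C)C#CC(=O)[C@H](O)C(C)(C)CO[Si](C)(C)C(C)(C)C | intermediate
8 | methylmagnesium bromide | C[Mg]Br | starting material
9 | bromomagnesium alkoxide of 7 (five-membered Mg chelate with the C8 ketone) | C[Si](C)(C)C#CC(=O)[C@H](O[Mg]Br)C(C)(C)CO[Si](C)(C)C(C)(C)C | intermediate (not isolated)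
10 | (3S,4R)-6-[(tert-butyldimethylsilyl)oxy]-3,5,5-trimethyl-1-(trimethylsilyl)hex-1-yne-3,4-diol | C[Si](C)(C)C#C[C@](C)(O)[C@H](O)C(C)(C)CO[Si](C)(C)C(C)(C)C | intermediate
11 | tert-butyldimethyl{2-methyl-2-[(4R,5S)-2,2,5-trimethyl-5-[(trimethylsilyl)ethynyl]-1,3-dioxolan-4-yl]propoxy}silane | CC(C)(C)[Si](C)(C)OCC(C)(C)[C@H]1OC(C)(C)O[C@@]1(C)C#C[Si](C)(C)C | intermediate
12 | 2-[(4R,5S)-5-ethynyl-2,2,5-trimethyl-1,3-dioxolan-4-yl]-2-methylpropan-1-ol | OCC(C)(C)[C@H]1OC(C)(C)O[C@@]1(C)C#C | intermediate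
13 | 2-[(4R,5S)-5-ethynyl-2,2,5-trimethyl-1,3-dioxolan-4-yl]-2-methylpropanal | O=CC(C)(C)[C@H]1OC(C)(C)O[C@@]1(C)C#C | intermediate (not isolated)
14 | 2-[(4R,5S)-5-ethynyl-2,2,5-trimethyl-1,3-dioxolan-4-yl]-2-methylpropanoic acid | OC(=O)C(C)(C)[C@H]1OC(C)(C)O[C@@]1(C)C#C | intermediate
15 | methyl 2-[(4R,5S)-5-ethynyl-2,2,5-trimethyl-1,3-dioxolan-4-yl]-2-methylpropanoate | COC(=O)C(C)(C)[C@H]1OC(C)(C)O[C@@]1(C)C#C | intermediate
16 | ethyl (R)-3-hydroxy-3-phenylpropanoate | CCOC(=O)C[C@@H](O)c1ccccc1 | starting material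
17 | (R)-3-hydroxy-N-methoxy-N-methyl-3-phenylpropanamide | CON(C)C(=O)C[C@@H](O)c1ccccc1 | intermediate
18 | (R)-N-methoxy-N-methyl-3-phenyl-3-[(triethylsilyl)oxy]propanamide | CON(C)C(=O)C[C@@H](O[Si](CC)(CC)CC)c1ccccc1 | intermediate
19 | lithium acetylide of alkyne ester 15 | COC(=O)C(C)(C)[C@H]1OC(C)(C)O[C@@]1(C)C#C[Li] | intermediate (not isolated)
20 | methyl 2-methyl-2-{(4R,5S)-2,2,5-trimethyl-5-[(5R)-3-oxo-5-phenyl-5-[(triethylsilyl)oxy]pent-1-yn-1-yl]-1,3-dioxolan-4-yl}propanoate | COC(=O)C(C)(C)[C@H]1OC(C)(C)O[C@@]1(C)C#CC(=O)C[C@@H](O[Si](CC)(CC)CC)c1ccccc1 | intermediate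
21 | methyl 2-{(4R,5S)-5-[(5R)-5-hydroxy-3-oxo-5-phenylpent-1-yn-1-yl]-2,2,5-trimethyl-1,3-dioxolan-4-yl}-2-methylpropanoate (key-step precursor) | COC(=O)C(C)(C)[C@H]1OC(C)(C)O[C@@]1(C)C#CC(=O)C[C@@H](O)c1ccccc1 | intermediate
22 | sodium alkoxide of 21 | COC(=O)C(C)(C)[C@H]1OC(C)(C)O[C@@]1(C)C#CC(=O)C[C@@H]([O-])c1ccccc1.[Na+] | intermediate (not isolated)
23 | sodium salt of the C4a carbanion of the monocyclic (6R)-6-phenyl-2,3-dihydro-4H-pyran-4-one (pyran closed, ester still open) | COC(=O)C(C)(C)[C@H]1OC(C)(C)O[C@@]1(C)C2=[C-]C(=O)C[C@H](c3ccccc3)O2.[Na+] | intermediate (not isolated)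
24 | (2R,7R,8R)-7,8-(isopropylidenedioxy)-6,6,8-trimethyl-2-phenyl-2,3,7,8-tetrahydro-4H-chromene-4,5(6H)-dione (key-step product) | O=C1C[C@H](c2ccccc2)OC2=C1C(=O)C(C)(C)[C@H]1OC(C)(C)O[C@@]21C | intermediate
25 | (2R,4R,7R,8R)-4-hydroxy-7,8-(isopropylidenedioxy)-6,6,8-trimethyl-2-phenyl-2,3,4,6,7,8-hexahydro-5H-chromen-5-one | O[C@@H]1C[C@H](c2ccccc2)OC2=C1C(=O)C(C)(C)[C@H]1OC(C)(C)O[C@@]21C | intermediate
26 | (2R,4R,7R,8R)-7,8-(isopropylidenedioxy)-6,6,8-trimethyl-5-oxo-2-phenyl-3,4,5,6,7,8-hexahydro-2H-chromen-4-yl acetate | CC(=O)O[C@@H]1C[C@H](c2ccccc2)OC2=C1C(=O)C(C)(C)[C@H]1OC(C)(C)O[C@@]21C | intermediate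
27 | (2R,4R,7R,8R)-7,8-dihydroxy-6,6,8-trimethyl-5-oxo-2-phenyl-3,4,5,6,7,8-hexahydro-2H-chromen-4-yl acetate (CNP0123729.1) | CC(=O)O[C@@H]1C[C@H](c2ccccc2)OC2=C1C(=O)C(C)(C)[C@@H](O)[C@@]2(C)O | target

**Step count**

Total: 16 steps. Longest linear sequence: 14 steps (steps 1–8 and 11–16, from D-pantolactone); the side branch is steps 9–10.

**Steps most likely to fail**

Step 13 (proposed new method). The alkyne π bond that the alkoxide must attack in the ring plane is not the one conjugated with C4=O, so the 6-endo-dig addition may be slow. Retro-aldol cleavage, dehydration through the C3 enolate, or proton capture at C4a before acylation can then take over. The liberated methoxide may also open the pyranone by β-elimination from C3. The fallback builds the same two bonds stepwise by known reactions and keeps the regiochemistry. It sets out from 21. AgOTf (10 mol %) in CH2Cl2 at rt closes the pyran alone by the known 6-endo cyclisation of β-hydroxy ynones and gives methyl 2-methyl-2-{(4R,5R)-2,2,5-trimethyl-5-[(6R)-4-oxo-6-phenyl-5,6-dihydro-4H-pyran-2-yl]-1,3-dioxolan-4-yl}propanoate F1. Electrophilic iodination of the vinylogous ester at C4a with N-iodosuccinimide in MeCN gives the C4a iodide F2. Iodine–magnesium exchange with i-PrMgCl·LiCl in THF at −40 °C gives the alkenylmagnesium chloride F3, which acylates itself on the neighbouring methyl ester (Parham-type cyclisation). The route is rejoined at 24.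

Step 14. Hydride may be delivered to the wrong face of C4, or some may go to C5 or add 1,4, on a cross-conjugated ene-dione for which substrate control is only inferred from simpler dihydropyranones.

Step 16. The acid needed to open the hindered acetonide may ionise the allylic C4–O bond (loss or scrambling of the acetate) or hydrolyse the ester before the acetal opens. The fallback moves the deprotection to the dione stage, where nothing is acid-sensitive, and relies on site selectivity instead of a protecting group. It sets out from 24. TFA/H2O (9:1) at 0 °C gives (2R,7R,8R)-7,8-dihydroxy-6,6,8-trimethyl-2-phenyl-2,3,7,8-tetrahydro-4H-chromene-4,5(6H)-dione F4. Luche reduction (NaBH4, CeCl3·7H2O, MeOH, −78 °C) gives (2R,4R,7R,8R)-4,7,8-trihydroxy-6,6,8-trimethyl-2-phenyl-2,3,4,6,7,8-hexahydro-5H-chromen-5-one F5. Ac2O (1.1 equiv) and pyridine in CH2Cl2 at 0 °C should acetylate only the allylic C4–OH, since C7–OH lies between two quaternary carbons and C8–OH is tertiary. The route is rejoined at 27.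

**Further compounds**

F1 | step 13 | methyl 2-methyl-2-{(4R,5R)-2,2,5-trimethyl-5-[(6R)-4-oxo-6-phenyl-5,6-dihydro-4H-pyran-2-yl]-1,3-dioxolan-4-yl}propanoate | COC(=O)C(C)(C)[C@H]1OC(C)(C)O[C@@]1(C)C2=CC(=O)C[C@H](c3ccccc3)O2
F2 | step 13 | methyl 2-{(4R,5R)-5-[(6R)-3-iodo-4-oxo-6-phenyl-5,6-dihydro-4H-pyran-2-yl]-2,2,5-trimethyl-1,3-dioxolan-4-yl}-2-methylpropanoate | COC(=O)C(C)(C)[C@H]1OC(C)(C)O[C@@]1(C)C2=C(I)C(=O)C[C@H](c3ccccc3)O2
F3 | step 13 | alkenylmagnesium chloride formed from F2 by iodine–magnesium exchange at C4a | COC(=O)C(C)(C)[C@H]1OC(C)(C)O[C@@]1(C)C2=C([Mg]Cl)C(=O)C[C@H](c3ccccc3)O2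
F4 | step 16 | (2R,7R,8R)-7,8-dihydroxy-6,6,8-trimethyl-2-phenyl-2,3,7,8-tetrahydro-4H-chromene-4,5(6H)-dione | O=C1C[C@H](c2ccccc2)OC2=C1C(=O)C(C)(C)[C@@H](O)[C@@]2(C)O
F5 | step 16 | (2R,4R,7R,8R)-4,7,8-trihydroxy-6,6,8-trimethyl-2-phenyl-2,3,4,6,7,8-hexahydro-5H-chromen-5-one | O[C@@H]1C[C@H](c2ccccc2)OC2=C1C(=O)C(C)(C)[C@@H](O)[C@@]2(C)O
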